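# Synthesis plan for CNP0154159.1 (18): copper-catalysed borylative allene–aldehyde cyclisation

## The problem

The target 18 is a 2,3-dihydro-1-benzofuran: a benzene ring (ring A) fused to a dihydrofuran (ring B). Both sp3 carbons of ring B are stereogenic, C2 (R) carrying a 3-oxoprop-1-en-2-yl group and C3 (S) carrying an isovalerate, and the two substituents are trans. C5 of ring A, para to the ring oxygen O1, carries a (1R)-1-acyloxyethyl group whose acyl part is (2R)-2-methylbutanoyl, so four stereocentres must be delivered as one isomer. The two side-chain centres lie across the arene from C2 and C3 and cannot direct them. They are best bought (the acid) or set by a catalyst (the carbinol), and C2/C3 then need a second catalyst-controlled event in which one ring centre controls the other.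

Several groups forbid rough treatment:
- The C3 ester is benzylic and flanked by C2–H, so loss of isovaleric acid gives an aromatic benzofuran.
- The C5 carbinol ester is a para-alkoxybenzylic ester. It ionises in acid and is expelled as a quinone methide as soon as O1 is a free phenoxide.
- The 2-methylbutanoate has an epimerisable α-carbon.
- The enal is a Michael acceptor and should appear last.

The feature that opens the structure is C2. It is at once the carbon bonded to O1 and the allylic carbon of a 1,1-disubstituted alkene, and its neighbour C3 is a carbinol carbon attached to ring A ortho to O1. The C2–C3 bond can therefore be read as the addition of an oxygen-substituted 2-metalloallyl unit to a salicylaldehyde carbonyl, and an aryloxyallene is the natural source of that unit.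

## Retrosynthesis

**18 to 16.** The formyl oxygen is removed first: 18 is traced to the isopropenyl diester 16 by cutting the C–O bonds of the aldehyde, an allylic oxidation of the vinylic methyl group in the forward sense. Placing this last keeps the enal away from phosphines, bases and palladium. Carrying an oxygenated C1 unit from the start would need a protecting group through every later step. 16 is one oxidation level simpler and its alkene is robust. The forward reaction must oxidise the methyl group, not the C2–H methine, and must not trigger acid-induced loss of the C3 ester.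

**16 to 14 and 15.** The C3–O bond of the isovalerate is cut on the alkyl side: 16 comes from the cis-alcohol 14 and 3-methylbutanoic acid 15 with inversion at C3. The reason lies one step further back. A closed transition state in the ring-forming step should give the 2,3-cis alcohol, whereas the target is trans. Cutting the acyl C–O bond (acylation with retention) would then need a separate inversion sequence. The inverting esterification corrects C3 and installs the ester in one operation. 14 lacks the elimination-prone ester. The forward reaction must be a clean SN2 displacement at a benzylic carbon in competition with elimination to the benzofuran.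

**14 to 13.** The vinylic methyl group is disconnected at the C(sp2)–CH3 bond, leading to the alkenylboronate 13. The boron is left on exactly this carbon by the ring-forming step, so the cut costs a single cross-coupling. Doing it at the alcohol stage, before the C3 ester exists, keeps aqueous base away from the ester that eliminates most easily. The forward reaction is the methylation of a hindered 1,1-disubstituted alkenylboronate with everything else unchanged.

**13 to 10 and 11 (key disconnection).** Ring B is opened at C2–C3 together with the C–B bond, leading to the allenyl ether aldehyde 10 and bis(pinacolato)diboron 11. Of the three cuts of ring B this is the only one that removes both ring stereocentres at once. A cut at O1–C2 leaves a stereodefined 1,2-difunctional chain and asks a free phenoxide to cyclise, which is the quinone methide hazard. A cut at C3–C3a leaves a configurationally fragile α-aryloxy aldehyde. 10 has no ring B and only the two side-chain stereocentres. The forward reaction must add a copper boryl to the allene and not to the aldehyde, bond C2 (not the CH2 terminus) to the carbonyl carbon, and choose one enantiomeric series under ligand control.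

**10 to 9, and 9 to 7 and 8.** The aldehyde of 10 is masked as the dimethyl acetal 9, and the side-chain ester C–O bond is cut to give the allenyl ether alcohol 7 and (2R)-2-methylbutanoic acid 8. The ester is introduced only here because it cannot coexist with a free phenoxide at O1 or with the strong base that makes the allene. The acetal hydrolysis asks for an acidity that cleaves an electron-rich aryl acetal but leaves the aryloxyallene and the benzylic ester alone. The esterification must not epimerise 8.

**7 to 6 to 5 to 4.** The allene of 7 is traced to the propargyl ether 6 by a prototropic shift, the (R)-carbinol of 6 to the ketone 5 by asymmetric transfer hydrogenation, and the acetal of 5 to the keto aldehyde 4. The acetal differentiates the two carbonyl groups: the aldehyde would be reduced before the ketone and would not survive alkoxide base. Each precursor is simpler by one functional-group operation. The reduction must be enantioselective without touching the alkyne, and the isomerisation must stop at the allene.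

**4 to 2 and 3, and 2 to 1.** The O–CH2 bond of 4 is cut to 5-acetyl-2-hydroxybenzaldehyde 2 and propargyl bromide 3. The formyl C–C bond of 2 is cut to 4-hydroxyacetophenone 1. The ortho-formylation needs the free phenol and is therefore the first step, before any group that a phenoxide would endanger is present. Compounds 1, 3, 8, 11 and 15 are purchased.

## Roads not taken

**Alternative 1:** The cut is through ring A at C3a–C7a, C4–C5 and C6–C7. In the forward sense RhCl(PPh3)3 would cyclotrimerise the tethered diyne (3S,4R)-3-(tert-butyldimethylsilyloxy)-5-methyl-4-[(trimethylsilyl)ethynyloxy]hex-5-en-1-yne (A2) with the propargylic ester (2R)-but-3-yn-2-yl (2R)-2-methylbutanoate (A3). This would close rings A and B together and give the silylated dihydrobenzofuran A1.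
- Merits: the plan is convergent, and the side-chain stereocentres arrive in one small fragment. No phenoxide ever sits para to the benzylic ester. That is a real advantage over the chosen plan, where this hazard dictates the order of the first seven steps.
- Weak points: the orientation of A3 (side chain at C5 or C6) rests only on the steering effect of the trimethylsilyl group. The silyl ynol ether A2 is a delicate fragment whose two stereocentres need their own asymmetric chemistry, so the C2/C3 problem is moved, not solved. Monovalent rhodium can ionise or rearrange a propargylic ester. After A1 there remain protodesilylation of the aryl silane under acid hostile to both benzylic C–O bonds, removal of the silyl ether, acylation and allylic oxidation.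
- Comparison: it is longer and heavier in protecting groups. The chosen plan keeps ring A intact and creates C2 and C3 in the ring-forming step itself.

**Alternative 2:** The cut is at O1–C2, with O1 reconnected to a gem-dimethyl carbon, so ring B is seen as a contracted chroman. Triflation (Tf2O, hindered pyridine) of the trans-chromanol (3R,4S)-3-hydroxy-2,2-dimethyl-6-[(1R)-1-[(2R)-2-methylbutanoyloxy]ethyl]-3,4-dihydro-2H-chromen-4-yl 3-methylbutanoate (A5) would make O1 migrate from the quaternary carbon to chroman C3 with inversion. Proton loss from the tertiary cation would give the isopropenyl diester A4, which is the same compound as 16.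
- Merits: A5 traces back to Jacobsen epoxidation with a chiral (salen)MnCl complex (trivalent manganese) and opening of the epoxide by 15, among the most dependable asymmetric chemistry for 2,2-dimethylchromenes. The trans relationship follows stereospecifically from the anti migration. The route would probably be two or three steps shorter. In these respects it is better than the chosen plan.
- Weak points: the trans-vicinal C4 isovalerate is ideally placed to displace the triflate itself (acyloxonium formation, acyl scrambling, cis products). The migrating O1–C bond is anti-periplanar to the leaving group only in the diequatorial conformer. The tertiary cation can also lose the C2 proton to give an enol ether, or be captured. The benzylic C4 ester can ionise under the same conditions.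
- Comparison: the chosen plan sets against this a C–C bond formation whose two selectivity questions are separable: enantioselectivity by the ligand, and the relative configuration by the inverting esterification. Its boron handle also gives a second, regiochemically unambiguous path to the enal, whereas A4 depends on the allylic oxidation alone. The ring contraction remains the most attractive reserve strategy.

**Alternative 3:** The cut is at C3–C3a. CrCl2 with catalytic NiCl2 would convert the aryl iodide of (1R)-1-[3-iodo-4-[(2R)-3-methyl-1-oxo-3-(triethylsilyloxy)butan-2-yl]oxyphenyl]ethyl (2R)-2-methylbutanoate (A7) into an arylchromium species. This would add to the tethered aldehyde (Nozaki–Hiyama–Kishi reaction) and give the trans carbinol A6.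
- Merits: the key step is an established reaction type, which the chosen key step is not. C2 comes from reliable asymmetric dihydroxylation chemistry and an inverting aryl ether formation.
- Weak points: the α-aryloxy aldehyde stereocentre of A7 is prone to epimerisation, and C3 is set only by substrate control of uncertain sense. Making the aryl ether of A7 again raises the phenoxide/benzylic ester conflict or forces a longer ordering. After A6 the tertiary silyl ether must be removed and dehydrated regioselectively towards the methyl group and not towards C2–H, before acylation and oxidation. Chromium is used in excess.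
- Comparison: it is safer at the ring closure but clearly longer afterwards, with a dehydration whose regiochemistry is as uncertain as anything in the chosen plan. The chosen plan sets two stereocentres catalytically and leaves the alkene already in place.

Key step: step 8

Assumption: which antipode of the bisphosphine leads to the 2R series in step 8 cannot be predicted with confidence; the route is written for the enantiomer of Ph-BPE [1,2-bis(2,5-diphenylphospholano)ethane] that delivers this series, to be fixed in a first screen.
Assumption: (2R)-2-methylbutanoic acid (8) is taken as a purchasable, enantiopure acid.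

## Route

Step 1
Reactants: 1 4-hydroxyacetophenone
Product: 2 5-acetyl-2-hydroxybenzaldehyde
Conditions: MgCl2, Et3N, (CH2O)n, MeCN, reflux; then 1 M HCl
Reagents that add atoms: paraformaldehyde (as formaldehyde), C=O
Why: Magnesium phenoxide-directed ortho-formylation (Casnati–Skattebøl reaction): the phenoxide–magnesium–formaldehyde complex delivers the C1 unit only ortho to oxygen, the para position being blocked by the acetyl group, and a second equivalent of formaldehyde oxidises the hydroxymethyl stage to the aldehyde.

Step 2
Reactants: 2 5-acetyl-2-hydroxybenzaldehyde; 3 propargyl bromide (3-bromoprop-1-yne)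
Product: 4 5-acetyl-2-(prop-2-yn-1-yloxy)benzaldehyde
Conditions: K2CO3, DMF, rt
Reagents that add atoms: none
Why: Williamson ether synthesis on an acidic, hydrogen-bonded phenol; carbonate is too weak to touch the ketone or the aldehyde, and the propargylic bromide is a fast SN2 partner.

Step 3
Reactants: 4 5-acetyl-2-(prop-2-yn-1-yloxy)benzaldehyde
Product: 5 1-[3-(dimethoxymethyl)-4-(prop-2-yn-1-yloxy)phenyl]ethan-1-one
Conditions: HC(OMe)3, PPTS (cat.), MeOH, rt; Et3N quench
Reagents that add atoms: trimethyl orthoformate, COC(OC)OC
Why: Acid-catalysed acetalisation; the aldehyde is far more electrophilic than the aryl methyl ketone, which is deactivated by the para alkoxy group, so only the aldehyde should be masked.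

Step 4
Reactants: 5 1-[3-(dimethoxymethyl)-4-(prop-2-yn-1-yloxy)phenyl]ethan-1-one
Product: 6 (1R)-1-[3-(dimethoxymethyl)-4-(prop-2-yn-1-yloxy)phenyl]ethan-1-ol
Conditions: RuCl[(R,R)-TsDPEN](p-cymene) (1 mol%), HCO2Na, H2O/MeOH, 40 °C
Reagents that add atoms: none
Why: Asymmetric transfer hydrogenation through the metal–ligand bifunctional six-membered transition state; the (R,R)-configured complex is the one that gives (R)-1-arylethanols from aryl methyl ketones, which sets the carbinol centre. Formate makes the reduction irreversible for this electron-rich ketone, and the near-neutral medium should leave the acetal and the alkyne alone.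

Step 5
Reactants: 6 (1R)-1-[3-(dimethoxymethyl)-4-(prop-2-yn-1-yloxy)phenyl]ethan-1-ol
Product: 7 (1R)-1-[3-(dimethoxymethyl)-4-(propa-1,2-dien-1-yloxy)phenyl]ethan-1-ol
Conditions: KOtBu (1.5 equiv), THF, 0 °C to rt; then H2O
Reagents that add atoms: none
Why: Base-mediated propargyl–allenyl isomerisation of an aryl propargyl ether; the first equivalent of base is held as the benzylic alkoxide and the excess effects the prototropic shift, the allenyl ether being collected as the kinetic product. No carbonyl group or ester is present at this stage, so the base finds nothing else to attack.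

Step 6
Reactants: 7 (1R)-1-[3-(dimethoxymethyl)-4-(propa-1,2-dien-1-yloxy)phenyl]ethan-1-ol; 8 (2R)-2-methylbutanoic acid
Product: 9 (1R)-1-[3-(dimethoxymethyl)-4-(propa-1,2-dien-1-yloxy)phenyl]ethyl (2R)-2-methylbutanoate
Conditions: DCC, DMAP (cat.), CH2Cl2, 0 °C to rt
Reagents that add atoms: none
Why: Steglich esterification; acyl transfer occurs at oxygen, so the carbinol centre is retained, and an α-alkyl acid should not epimerise with catalytic DMAP at 0 °C. O1 is already capped, so no quinone methide can form.

Step 7
Reactants: 9 (1R)-1-[3-(dimethoxymethyl)-4-(propa-1,2-dien-1-yloxy)phenyl]ethyl (2R)-2-methylbutanoate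
Product: 10 (1R)-1-[3-formyl-4-(propa-1,2-dien-1-yloxy)phenyl]ethyl (2R)-2-methylbutanoate
Conditions: PPTS (cat.), acetone/H2O (10:1), rt
Reagents that add atoms: water, O
Why: Mild acetal hydrolysis; the dimethyl acetal of an ortho-alkoxybenzaldehyde ionises far faster than an aryloxyallene is protonated or a benzylic ester is ionised at this acidity, so only the aldehyde should be released.

Step 8
Reactants: 10 (1R)-1-[3-formyl-4-(propa-1,2-dien-1-yloxy)phenyl]ethyl (2R)-2-methylbutanoate; 11 bis(pinacolato)diboron
Product: 13 (1R)-1-[(2R,3R)-3-hydroxy-2-[1-(4,4,5,5-tetramethyl-1,3,2-dioxaborolan-2-yl)ethenyl]-2,3-dihydro-1-benzofuran-5-yl]ethyl (2R)-2-methylbutanoate, via C3 O-pinacolboryl ether 12 (not isolated)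
Conditions: CuCl (5 mol%), Ph-BPE (6 mol%, in the antipode that leads to the 2R series), NaOtBu (10 mol%), THF, 0 °C to rt; then aq NH4Cl
Reagents that add atoms: none
Why: Proposed new method: a ligated copper boryl, formed from CuCl, NaOtBu and 11, should add across the terminal double bond of the aryloxyallene with boron on the central carbon, and the resulting 2-borylallylcopper should attack the ortho aldehyde through its aryloxy-bearing terminus; the closest known reaction types are the intermolecular copper-catalysed enantioselective borylative coupling of monosubstituted allenes with aldehydes and the copper-catalysed borylative cyclisation of carbon-tethered allenyl ketones, neither of which has been shown for an aryloxyallene closing onto an aldehyde through its oxygen-bearing carbon. Ring B closes in a 5-exo-trig mode (C2 onto the carbonyl carbon C3); attack through the CH2 terminus would need a seven-membered ring and should not compete. C2 is set by the chiral bisphosphine on monovalent copper, which selects the face of the allyl terminus, the side-chain stereocentres being too remote to help or interfere. C3 is set relative to C2 by the closed six-membered transition state in which copper is bound to the carbonyl oxygen: with the planar aryl ether as tether the carbonyl oxygen and the borylated vinyl carbon must lie on the same side of the forming ring, so the cis (2R,3R) alcohol is expected, as in other cyclisations of allene-derived 2-metalloallyl species onto aldehydes. The step needs chemoselectivity for the allene over the aldehyde in the boryl addition, which the high reactivity of allenes towards copper boryls and the low electrophilicity of an ortho-alkoxybenzaldehyde should secure. Compound 11 turns over the copper alkoxide to the O-boryl ether 12, which the aqueous work-up hydrolyses to 13.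

Step 9
Reactants: 13 (1R)-1-[(2R,3R)-3-hydroxy-2-[1-(4,4,5,5-tetramethyl-1,3,2-dioxaborolan-2-yl)ethenyl]-2,3-dihydro-1-benzofuran-5-yl]ethyl (2R)-2-methylbutanoate
Product: 14 (1R)-1-[(2R,3R)-3-hydroxy-2-(prop-1-en-2-yl)-2,3-dihydro-1-benzofuran-5-yl]ethyl (2R)-2-methylbutanoate
Conditions: MeI, Pd2(dba)3 (2.5 mol%), P(o-tol)3 (10 mol%), K2CO3, DMF/H2O (9:1), 60 °C
Reagents that add atoms: iodomethane, CI
Why: Suzuki–Miyaura methylation of an alkenylboronic ester: zerovalent palladium adds iodomethane, the base-activated boronate transmetalates and reductive elimination forms the C(sp2)–CH3 bond; C2 and C3 are not involved, and the free hydroxyl is tolerated.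

Step 10
Reactants: 14 (1R)-1-[(2R,3R)-3-hydroxy-2-(prop-1-en-2-yl)-2,3-dihydro-1-benzofuran-5-yl]ethyl (2R)-2-methylbutanoate; 15 3-methylbutanoic acid
Product: 16 (2R,3S)-5-[(1R)-1-[(2R)-2-methylbutanoyloxy]ethyl]-2-(prop-1-en-2-yl)-2,3-dihydro-1-benzofuran-3-yl 3-methylbutanoate
Conditions: PPh3, DIAD, THF, 0 °C to rt
Reagents that add atoms: none
Why: Mitsunobu reaction: the carboxylate displaces the alkoxyphosphonium group at C3 in an SN2 step with inversion (3R to 3S), approaching the face that carries only C2–H and is opposite to the isopropenyl group. This sets the trans relationship and installs the isovalerate in one operation.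

Step 11
Reactants: 16 (2R,3S)-5-[(1R)-1-[(2R)-2-methylbutanoyloxy]ethyl]-2-(prop-1-en-2-yl)-2,3-dihydro-1-benzofuran-3-yl 3-methylbutanoate
Product: 18 (2R,3S)-5-[(1R)-1-[(2R)-2-methylbutanoyloxy]ethyl]-2-(3-oxoprop-1-en-2-yl)-2,3-dihydro-1-benzofuran-3-yl 3-methylbutanoate, via allylic alcohol 17 (not isolated)
Conditions: SeO2 (2 equiv), 1,4-dioxane, 70 °C
Reagents that add atoms: selenium dioxide, O=[Se]=O
Why: Riley allylic oxidation: ene reaction at the terminal CH2 followed by a [2,3]-sigmatropic shift oxidises the methyl group of the 1,1-disubstituted alkene, which is preferred over the C2–H methine (tertiary, ring-bound and deactivated by O1), and the allylic alcohol 17 is oxidised on to the enal. No stereocentre is touched, and the trans ester has no C2–H anti to the C3–O bond, which should slow elimination.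

## Compound list

1 | 4-hydroxyacetophenone | CC(=O)c1ccc(O)cc1 | starting material
2 | 5-acetyl-2-hydroxybenzaldehyde | CC(=O)c1ccc(O)c(C=O)c1 | intermediate
3 | propargyl bromide (3-bromoprop-1-yne) | C#CCBr | starting material
4 | 5-acetyl-2-(prop-2-yn-1-yloxy)benzaldehyde | CC(=O)c1ccc(OCC#C)c(C=O)c1 | intermediate
5 | 1-[3-(dimethoxymethyl)-4-(prop-2-yn-1-yloxy)phenyl]ethan-1-one | CC(=O)c1ccc(OCC#C)c(C(OC)OC)c1 | intermediate
6 | (1R)-1-[3-(dimethoxymethyl)-4-(prop-2-yn-1-yloxy)phenyl]ethan-1-ol | C#CCOc1ccc([C@@H](C)O)cc1C(OC)OC | intermediate
7 | (1R)-1-[3-(dimethoxymethyl)-4-(propa-1,2-dien-1-yloxy)phenyl]ethan-1-ol | C=C=COc1ccc([C@@H](C)O)cc1C(OC)OC | intermediate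
8 | (2R)-2-methylbutanoic acid | CC[C@@H](C)C(=O)O | starting material
9 | (1R)-1-[3-(dimethoxymethyl)-4-(propa-1,2-dien-1-yloxy)phenyl]ethyl (2R)-2-methylbutanoate | C=C=COc1ccc([C@@H](C)OC(=O)[C@H](C)CC)cc1C(OC)OC | intermediate
10 | (1R)-1-[3-formyl-4-(propa-1,2-dien-1-yloxy)phenyl]ethyl (2R)-2-methylbutanoate | C=C=COc1ccc([C@@H](C)OC(=O)[C@H](C)CC)cc1C=O | intermediate
11 | bis(pinacolato)diboron | CC1(C)OB(OC1(C)C)B1OC(C)(C)C(C)(C)O1 | starting material
12 | (1R)-1-[(2R,3R)-3-[(4,4,5,5-tetramethyl-1,3,2-dioxaborolan-2-yl)oxy]-2-[1-(4,4,5,5-tetramethyl-1,3,2-dioxaborolan-2-yl)ethenyl]-2,3-dihydro-1-benzofuran-5-yl]ethyl (2R)-2-methylbutanoate | C=C(B1OC(C)(C)C(C)(C)O1)[C@H]1Oc2ccc([C@@H](C)OC(=O)[C@H](C)CC)cc2[C@H]1OB1OC(C)(C)C(C)(C)O1 | intermediate (not isolated)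
13 | (1R)-1-[(2R,3R)-3-hydroxy-2-[1-(4,4,5,5-tetramethyl-1,3,2-dioxaborolan-2-yl)ethenyl]-2,3-dihydro-1-benzofuran-5-yl]ethyl (2R)-2-methylbutanoate (cis) | C=C(B1OC(C)(C)C(C)(C)O1)[C@H]1Oc2ccc([C@@H](C)OC(=O)[C@H](C)CC)cc2[C@H]1O | intermediate
14 | (1R)-1-[(2R,3R)-3-hydroxy-2-(prop-1-en-2-yl)-2,3-dihydro-1-benzofuran-5-yl]ethyl (2R)-2-methylbutanoate (cis) | C=C(C)[C@H]1Oc2ccc([C@@H](C)OC(=O)[C@H](C)CC)cc2[C@H]1O | intermediate
15 | 3-methylbutanoic acid (isovaleric acid) | CC(C)CC(=O)O | starting material
16 | (2R,3S)-5-[(1R)-1-[(2R)-2-methylbutanoyloxy]ethyl]-2-(prop-1-en-2-yl)-2,3-dihydro-1-benzofuran-3-yl 3-methylbutanoate (trans) | C=C(C)[C@H]1Oc2ccc([C@@H](C)OC(=O)[C@H](C)CC)cc2[C@@H]1OC(=O)CC(C)C | intermediate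
17 | (2R,3S)-2-(3-hydroxyprop-1-en-2-yl)-5-[(1R)-1-[(2R)-2-methylbutanoyloxy]ethyl]-2,3-dihydro-1-benzofuran-3-yl 3-methylbutanoate | C=C(CO)[C@H]1Oc2ccc([C@@H](C)OC(=O)[C@H](C)CC)cc2[C@@H]1OC(=O)CC(C)C | intermediate (not isolated)
18 | (2R,3S)-5-[(1R)-1-[(2R)-2-methylbutanoyloxy]ethyl]-2-(3-oxoprop-1-en-2-yl)-2,3-dihydro-1-benzofuran-3-yl 3-methylbutanoate (CNP0154159.1) | C=C(C=O)[C@H]1Oc2ccc([C@@H](C)OC(=O)[C@H](C)CC)cc2[C@@H]1OC(=O)CC(C)C | target

## Step count and least certain steps

Total step count: 11. Longest linear sequence: 11 steps (1 to 18); 3, 8, 11 and 15 enter as purchased reagents.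

**Step 8 (key step, new method).**
- What may go wrong: the copper boryl may add to the aldehyde instead of the allene. The allylcopper may be protonated or may eliminate before it cyclises. Enantioselection may be poor because the ligand has to differentiate the faces of a heteroatom-substituted allyl terminus for which there is no model. Catalytic alkoxide may slowly erode the ester α-centre.
- The relative configuration is the least worrying point. A trans-selective closure would only replace the inverting esterification of step 10 by a plain acylation with retention.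
- Fallback (known chemistry; the same C2–C3 bond by enamine aldol chemistry). It sets out from 6 and returns at 14. Steglich esterification of 6 with 8 gives (1R)-1-[3-(dimethoxymethyl)-4-(prop-2-yn-1-yloxy)phenyl]ethyl (2R)-2-methylbutanoate F1. Gold-catalysed Markovnikov hydration of the terminal alkyne (Ph3PAuNTf2, monovalent gold, aqueous dioxane with a trace of PPTS, which also frees the aldehyde) gives (1R)-1-[3-formyl-4-(2-oxopropoxy)phenyl]ethyl (2R)-2-methylbutanoate F2. Proline-catalysed 5-enolexo aldol cyclisation, a known entry to cis-2-acyl-3-hydroxy-2,3-dihydrobenzofurans, gives (1R)-1-[(2S,3R)-2-acetyl-3-hydroxy-2,3-dihydro-1-benzofuran-5-yl]ethyl (2R)-2-methylbutanoate F3, the proline antipode being chosen for this sense. Non-basic titanium methylenation of the ketone (Zn, CH2Br2, TiCl4) then gives 14.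

**Step 10 (Mitsunobu inversion).**
- What may go wrong: in the activated cis alcohol, C2–H is anti to the leaving group, so elimination to the aromatic benzofuran competes with substitution. Partial ionisation at the benzylic C3 would cost stereospecificity. Acyl transfer through an acyloxyphosphonium ion would give retention.
- Fallback, from 14 back to 16. Mitsunobu reaction with the more acidic chloroacetic acid, which substitutes faster and is a weaker base, gives (2R,3S)-5-[(1R)-1-[(2R)-2-methylbutanoyloxy]ethyl]-2-(prop-1-en-2-yl)-2,3-dihydro-1-benzofuran-3-yl chloroacetate F4. Neutral removal of the chloroacetyl group with thiourea and NaHCO3 in ethanol gives (1R)-1-[(2R,3S)-3-hydroxy-2-(prop-1-en-2-yl)-2,3-dihydro-1-benzofuran-5-yl]ethyl (2R)-2-methylbutanoate F5. Acylation with isovaleric anhydride and DMAP gives 16 with retention.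

**Step 9 (Suzuki methylation).**
- What may go wrong: transmetalation of the hindered 1,1-disubstituted alkenylboronate may be slow and lead to protodeboronation. Zerovalent palladium may ionise the allylic C2–O1 bond, with ring opening or loss of configuration at C2. Aqueous carbonate may partly hydrolyse the side-chain ester.
- Fallback without palladium, from 13 to 17 and on to 18, bypassing 14 and 16. Mitsunobu reaction of 13 with 15 gives (2R,3S)-5-[(1R)-1-[(2R)-2-methylbutanoyloxy]ethyl]-2-[1-(4,4,5,5-tetramethyl-1,3,2-dioxaborolan-2-yl)ethenyl]-2,3-dihydro-1-benzofuran-3-yl 3-methylbutanoate F6. Matteson homologation (BrCH2Cl, n-BuLi, THF, −78 °C, carbenoid generated in the presence of the boronate so that ate-complex formation outruns attack on the esters) gives the allylboronate (2R,3S)-5-[(1R)-1-[(2R)-2-methylbutanoyloxy]ethyl]-2-[3-(4,4,5,5-tetramethyl-1,3,2-dioxaborolan-2-yl)prop-1-en-2-yl]-2,3-dihydro-1-benzofuran-3-yl 3-methylbutanoate F7. Oxidation with NaBO3·4H2O gives 17, here isolated, and MnO2 in CH2Cl2 takes 17 to 18.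

**Step 11 (SeO2 oxidation).**
- What may go wrong: the oxidation may stop at the allylic alcohol stage. Selenous acid at 70 °C may promote loss of isovaleric acid across C2–C3. Some attack at C2–H is possible.
- Fallback, from 16 to 18 by a different oxidation principle. Schenck ene reaction with singlet oxygen (O2, tetraphenylporphyrin, visible light, CH2Cl2, 0 °C) gives (2R,3S)-2-(3-hydroperoxyprop-1-en-2-yl)-5-[(1R)-1-[(2R)-2-methylbutanoyloxy]ethyl]-2,3-dihydro-1-benzofuran-3-yl 3-methylbutanoate F8. Dehydration of this primary allylic hydroperoxide with Ac2O and pyridine (Kornblum–DeLaMare type) gives 18 under non-acidic conditions.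

**Step 5 (propargyl to allenyl isomerisation).**
- What may go wrong: with excess base the allene may isomerise further to the 1-propynyl ether. The alkoxide may sequester the base and slow the reaction. Hydride exchange could erode the carbinol centre if traces of ketone 5 are carried over.
- Fallback, from 6 back to 7, removing the alkoxide from the base step. Silylation (TESCl, imidazole) gives triethyl{(1R)-1-[3-(dimethoxymethyl)-4-(prop-2-yn-1-yloxy)phenyl]ethoxy}silane F9. Isomerisation with catalytic KOtBu in THF gives triethyl{(1R)-1-[3-(dimethoxymethyl)-4-(propa-1,2-dien-1-yloxy)phenyl]ethoxy}silane F10. TBAF buffered with acetic acid then gives 7.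

## Further compounds

F1 | step 8 | (1R)-1-[3-(dimethoxymethyl)-4-(prop-2-yn-1-yloxy)phenyl]ethyl (2R)-2-methylbutanoate | C#CCOc1ccc([C@@H](C)OC(=O)[C@H](C)CC)cc1C(OC)OC
F2 | step 8 | (1R)-1-[3-formyl-4-(2-oxopropoxy)phenyl]ethyl (2R)-2-methylbutanoate | CC(=O)COc1ccc([C@@H](C)OC(=O)[C@H](C)CC)cc1C=O
F3 | step 8 | (1R)-1-[(2S,3R)-2-acetyl-3-hydroxy-2,3-dihydro-1-benzofuran-5-yl]ethyl (2R)-2-methylbutanoate (cis) | CC(=O)[C@H]1Oc2ccc([C@@H](C)OC(=O)[C@H](C)CC)cc2[C@H]1O
F4 | step 10 | (2R,3S)-5-[(1R)-1-[(2R)-2-methylbutanoyloxy]ethyl]-2-(prop-1-en-2-yl)-2,3-dihydro-1-benzofuran-3-yl chloroacetate | C=C(C)[C@H]1Oc2ccc([C@@H](C)OC(=O)[C@H](C)CC)cc2[C@@H]1OC(=O)CCl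
F5 | step 10 | (1R)-1-[(2R,3S)-3-hydroxy-2-(prop-1-en-2-yl)-2,3-dihydro-1-benzofuran-5-yl]ethyl (2R)-2-methylbutanoate (trans) | C=C(C)[C@H]1Oc2ccc([C@@H](C)OC(=O)[C@H](C)CC)cc2[C@@H]1O
F6 | step 9 | (2R,3S)-5-[(1R)-1-[(2R)-2-methylbutanoyloxy]ethyl]-2-[1-(4,4,5,5-tetramethyl-1,3,2-dioxaborolan-2-yl)ethenyl]-2,3-dihydro-1-benzofuran-3-yl 3-methylbutanoate | C=C(B1OC(C)(C)C(C)(C)O1)[C@H]1Oc2ccc([C@@H](C)OC(=O)[C@H](C)CC)cc2[C@@H]1OC(=O)CC(C)C
F7 | step 9 | (2R,3S)-5-[(1R)-1-[(2R)-2-methylbutanoyloxy]ethyl]-2-[3-(4,4,5,5-tetramethyl-1,3,2-dioxaborolan-2-yl)prop-1-en-2-yl]-2,3-dihydro-1-benzofuran-3-yl 3-methylbutanoate | C=C(CB1OC(C)(C)C(C)(C)O1)[C@H]1Oc2ccc([C@@H](C)OC(=O)[C@H](C)CC)cc2[C@@H]1OC(=O)CC(C)C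
F8 | step 11 | (2R,3S)-2-(3-hydroperoxyprop-1-en-2-yl)-5-[(1R)-1-[(2R)-2-methylbutanoyloxy]ethyl]-2,3-dihydro-1-benzofuran-3-yl 3-methylbutanoate | C=C(COO)[C@H]1Oc2ccc([C@@H](C)OC(=O)[C@H](C)CC)cc2[C@@H]1OC(=O)CC(C)C
F9 | step 5 | triethyl{(1R)-1-[3-(dimethoxymethyl)-4-(prop-2-yn-1-yloxy)phenyl]ethoxy}silane | C#CCOc1ccc([C@@H](C)O[Si](CC)(CC)CC)cc1C(OC)OC
F10 | step 5 | triethyl{(1R)-1-[3-(dimethoxymethyl)-4-(propa-1,2-dien-1-yloxy)phenyl]ethoxy}silane | C=C=COc1ccc([C@@H](C)O[Si](CC)(CC)CC)cc1C(OC)OC
A1 | alternative 1 | (1R)-1-[(2R,3S)-3-(tert-butyldimethylsilyloxy)-2-(prop-1-en-2-yl)-7-(trimethylsilyl)-2,3-dihydro-1-benzofuran-5-yl]ethyl (2R)-2-methylbutanoate | C=C(C)[C@H]1Oc2c([Si](C)(C)C)cc([C@@H](C)OC(=O)[C@H](C)CC)cc2[C@@H]1O[Si](C)(C)C(C)(C)C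
A2 | alternative 1 | (3S,4R)-3-(tert-butyldimethylsilyloxy)-5-methyl-4-[(trimethylsilyl)ethynyloxy]hex-5-en-1-yne | C=C(C)[C@H]([C@@H](O[Si](C)(C)C(C)(C)C)C#C)OC#C[Si](C)(C)C
A3 | alternative 1 | (2R)-but-3-yn-2-yl (2R)-2-methylbutanoate | C#C[C@@H](C)OC(=O)[C@H](C)CC
A4 | alternative 2 | (2R,3S)-5-[(1R)-1-[(2R)-2-methylbutanoyloxy]ethyl]-2-(prop-1-en-2-yl)-2,3-dihydro-1-benzofuran-3-yl 3-methylbutanoate (identical with 16) | C=C(C)[C@H]1Oc2ccc([C@@H](C)OC(=O)[C@H](C)CC)cc2[C@@H]1OC(=O)CC(C)C
A5 | alternative 2 | (3R,4S)-3-hydroxy-2,2-dimethyl-6-[(1R)-1-[(2R)-2-methylbutanoyloxy]ethyl]-3,4-dihydro-2H-chromen-4-yl 3-methylbutanoate (trans) | CC1(C)Oc2ccc([C@@H](C)OC(=O)[C@H](C)CC)cc2[C@H](OC(=O)CC(C)C)[C@H]1O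
A6 | alternative 3 | (1R)-1-[(2S,3S)-3-hydroxy-2-[2-(triethylsilyloxy)propan-2-yl]-2,3-dihydro-1-benzofuran-5-yl]ethyl (2R)-2-methylbutanoate (trans) | CC[Si](CC)(CC)OC(C)(C)[C@H]1Oc2ccc([C@@H](C)OC(=O)[C@H](C)CC)cc2[C@@H]1O
A7 | alternative 3 | (1R)-1-[3-iodo-4-[(2R)-3-methyl-1-oxo-3-(triethylsilyloxy)butan-2-yl]oxyphenyl]ethyl (2R)-2-methylbutanoate | CC[Si](CC)(CC)OC(C)(C)[C@H](C=O)Oc1ccc([C@@H](C)OC(=O)[C@H](C)CC)cc1I
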